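With cyclopenta[c]pyran locants (C1 aryl-bearing, O2, C3, C4, C4a, C5–C7, C7a), the cyclopentane ring C4a–C5–C6–C7–C7a hides a ring-contracted carvone. C7 (CHMe) and C7a flank the exocyclic carbon C1 just as the two α-carbons flank the carbonyl of trans-dihydrocarvone, whose isopropenyl group supplies C4, its methyl and C3. The key step, a photochemical Wolff rearrangement of the monocyclic 6-diazo ketone, makes the C7–C7a bond, closes the cyclopentane and ejects the carbonyl carbon as C1 in one operation. Enol-ether lithiation/acylation at C3, Friedel–Crafts union of C1 with 4-hydroxy-5-methylcoumarin and carbonyl-O-methylation complete the target.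

Key step: step 3

Remark on the chemistry: C4 in 8 and 9 and the anomeric centre C1 in 10, 11, 14 and 15 are epimer mixtures of no consequence (C4 becomes sp2 in step 5, C1 is set anew in step 10), so their SMILES leave these centres undefined. 2'-Hydroxy-6'-methylacetophenone is assumed to be a catalogue compound.

Step 1
Reactants: 1 (S)-(+)-carvone
Product: 3 (2S,5S)-2-methyl-5-(prop-1-en-2-yl)cyclohexan-1-one, via lithium enolate 2 (not isolated)
Conditions: Li, NH3 (l), THF, t-BuOH (1 equiv), −78 °C; then NH4Cl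
Reagents that add atoms: none
Why: Dissolving-metal (Birch-type) conjugate reduction touches only the enone; protonation of enolate 2 on quench should place the 2-methyl group equatorial, giving mainly the trans (2S,5S) ketone, while C5 comes unchanged from carvone.

Step 2
Reactants: 3 (2S,5S)-2-methyl-5-(prop-1-en-2-yl)cyclohexan-1-one
Product: 5 (3R,6S)-2-diazo-6-methyl-3-(prop-1-en-2-yl)cyclohexan-1-one, via trifluoroacetyl ketone 4 (not isolated)
Conditions: LiN(SiMe3)2, THF, −78 °C; CF3CO2CH2CF3, −78 °C; then MeSO2N3, Et3N, H2O, MeCN, rt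
Reagents that add atoms: methanesulfonyl azide CS(=O)(=O)N=[N+]=[N-]
Why: Kinetic deprotonation occurs at the CH2 flank and not at the CHMe flank, Claisen trifluoroacetylation with CF3CO2CH2CF3 gives 4, and Regitz-type detrifluoroacetylative diazo transfer places the diazo group on that carbon only, leaving both stereocentres untouched.

Step 3
Reactants: 5 (3R,6S)-2-diazo-6-methyl-3-(prop-1-en-2-yl)cyclohexan-1-one
Product: 7 methyl (1R,2S,5S)-2-methyl-5-(prop-1-en-2-yl)cyclopentane-1-carboxylate, via ketene 6 (not isolated)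
Conditions: hν (medium-pressure Hg lamp, Pyrex filter), MeOH, high dilution, −20 °C
Reagents that add atoms: methanol CO
Why: Light expels N2 from the s-cis-locked diazo ketone and the CHMe ring carbon (future C7) shifts from the carbonyl carbon to the diazo carbon (future C7a) in a concerted Wolff rearrangement, creating the C7–C7a bond and pushing the former carbonyl carbon out of the ring as the ketene carbon of 6 (future C1). The closest known reaction type is the photochemical Wolff ring contraction of 2-diazocycloalkanones with alcohol trapping. The cyclopentane closes by a 1,2-alkyl shift (six-to-five ring contraction, a three-centre suprafacial migration and not a chain cyclisation). C7 migrates with retention and C4a is untouched, so both keep the configuration of 3; the new centre C7a is set when methanol adds to the ketene and the ester enol is protonated from the face anti to the isopropenyl group at C4a (syn to the smaller methyl at C7), which should place the ester cis to isopropenyl and trans to methyl. The step needs migration to win over 1,2-hydride shift, O–H insertion and intermolecular cyclopropanation, which the rigid s-cis geometry of the cyclic diazo ketone and high dilution in methanol secure; regiochemistry is fixed because only one carbon besides the diazo carbon is bonded to the carbonyl.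

Step 4
Reactants: 7 methyl (1R,2S,5S)-2-methyl-5-(prop-1-en-2-yl)cyclopentane-1-carboxylate
Product: 8 2-[(1R,2R,3S)-2-(hydroxymethyl)-3-methylcyclopentyl]propan-1-ol
Conditions: BH3·SMe2 (excess), THF, 0 °C to reflux; then NaOH, H2O2, 0 °C to rt
Reagents that add atoms: hydrogen peroxide OO
Why: Borane hydroborates the 1,1-disubstituted alkene in the anti-Markovnikov sense and reduces the ester in refluxing THF, so hydroboration–oxidation and ester reduction should occur in one flask; C4 forms as an epimer mixture that step 5 erases, and C7a is no longer epimerisable.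

Step 5
Reactants: 8 2-[(1R,2R,3S)-2-(hydroxymethyl)-3-methylcyclopentyl]propan-1-ol
Product: 10 (4aS,7S,7aR)-4,7-dimethyl-1,4a,5,6,7,7a-hexahydrocyclopenta[c]pyran-1-ol, via iridodial dialdehyde 9 (not isolated)
Conditions: (COCl)2, DMSO, CH2Cl2, −78 °C; Et3N, −78 to 0 °C; aqueous NaHCO3 work-up
Reagents that add atoms: none
Why: Swern oxidation gives dialdehyde 9, which by ring–chain tautomerism (enol oxygen of the C3 aldehyde adding to the cis-disposed C1 aldehyde) should close to the cis-fused enol-ether lactol; C4 becomes sp2 and the cis ring fusion follows from the C4a/C7a configuration already present.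

Step 6
Reactants: 10 (4aS,7S,7aR)-4,7-dimethyl-1,4a,5,6,7,7a-hexahydrocyclopenta[c]pyran-1-ol
Product: 11 triisopropyl{[(4aS,7S,7aR)-4,7-dimethyl-1,4a,5,6,7,7a-hexahydrocyclopenta[c]pyran-1-yl]oxy}silane
Conditions: i-Pr3SiCl, imidazole, DMAP (cat.), DMF, rt
Reagents that add atoms: triisopropylsilyl chloride CC(C)[Si](Cl)(C(C)C)C(C)C
Why: Silylation of the anomeric hydroxyl traps the lactol as a base-stable acetal; the triisopropylsilyl group should resist t-BuLi in step 8 yet ionise under Lewis acid in step 10.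

Step 7
Reactants: 12 3-methylbutanoyl chloride
Product: 13 N-methoxy-N,3-dimethylbutanamide
Conditions: MeNH(OMe)·HCl, pyridine, CH2Cl2, 0 °C to rt
Reagents that add atoms: N,O-dimethylhydroxylamine hydrochloride CNOC.Cl
Why: Simple N-acylation of the hydroxylamine by the acid chloride gives the Weinreb amide.

Step 8
Reactants: 11 triisopropyl{[(4aS,7S,7aR)-4,7-dimethyl-1,4a,5,6,7,7a-hexahydrocyclopenta[c]pyran-1-yl]oxy}silane; 13 N-methoxy-N,3-dimethylbutanamide
Product: 15 1-[(4aS,7S,7aR)-4,7-dimethyl-1-(triisopropylsilyloxy)-1,4a,5,6,7,7a-hexahydrocyclopenta[c]pyran-3-yl]-3-methylbutan-1-one, via C3-lithio enol ether 14 (not isolated)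
Conditions: t-BuLi, THF, −78 to 0 °C; then 13 (excess), −78 to 0 °C; NH4Cl (aq)
Reagents that add atoms: none
Why: Oxygen-directed α-lithiation of the cyclic enol ether at the vinylic C3–H gives 14, which adds once to the Weinreb amide through a chelated tetrahedral intermediate (Weinreb ketone synthesis); no stereocentre is touched.

Step 9
Reactants: 16 1-(2-hydroxy-6-methylphenyl)ethan-1-one
Product: 17 4-hydroxy-5-methyl-2H-chromen-2-one
Conditions: NaH, (EtO)2CO, toluene, reflux; then HCl (aq)
Reagents that add atoms: diethyl carbonate CCOC(=O)OCC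
Why: Claisen-type acylation of the methyl ketone enolate by the carbonate and lactonisation onto the phenoxide should give the 4-hydroxycoumarin.

Step 10
Reactants: 15 1-[(4aS,7S,7aR)-4,7-dimethyl-1-(triisopropylsilyloxy)-1,4a,5,6,7,7a-hexahydrocyclopenta[c]pyran-3-yl]-3-methylbutan-1-one; 17 4-hydroxy-5-methyl-2H-chromen-2-one
Product: 18 4-hydroxy-5-methyl-3-[(1R,4aS,7S,7aR)-4,7-dimethyl-3-(3-methylbutanoyl)-1,4a,5,6,7,7a-hexahydrocyclopenta[c]pyran-1-yl]-2H-chromen-2-one
Conditions: BF3·OEt2 (20 mol%), 4 Å molecular sieves, CH2Cl2, −40 to 0 °C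
Reagents that add atoms: none
Why: BF3 ionises the silyl acetal to the C1 oxocarbenium ion, which the nucleophilic C3 of the hydroxycoumarin attacks (Friedel–Crafts-type C-glycosylation) on the convex face anti to the C7a–C7 bond, setting (1R) with the aryl group trans to the cyclopentane; this should also be the thermodynamic epimer, so reversible ionisation reinforces it.

Step 11
Reactants: 18 4-hydroxy-5-methyl-3-[(1R,4aS,7S,7aR)-4,7-dimethyl-3-(3-methylbutanoyl)-1,4a,5,6,7,7a-hexahydrocyclopenta[c]pyran-1-yl]-2H-chromen-2-one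
Product: 20 2-methoxy-5-methyl-3-[(1R,4aS,7S,7aR)-4,7-dimethyl-3-(3-methylbutanoyl)-1,4a,5,6,7,7a-hexahydrocyclopenta[c]pyran-1-yl]-4H-chromen-4-one, via pyrylium triflate 19 (not isolated)
Conditions: MeOTf, CH2Cl2, 0 °C to rt; then NaHCO3 (aq)
Reagents that add atoms: methyl trifluoromethanesulfonate COS(=O)(=O)C(F)(F)F
Why: The neutral vinylogous acid should be alkylated by the hard electrophile at its most basic site, the lactone carbonyl oxygen, giving pyrylium salt 19 that loses the 4-OH proton on work-up to the 2-methoxy-γ-pyrone, as in the preparation of α-methoxy-γ-pyrones from 4-hydroxy-2-pyranones; the peri 5-methyl group and the bulky C3 substituent further shield the 4-oxygen.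

Compound list
1 | (S)-(+)-carvone, (5S)-2-methyl-5-(prop-1-en-2-yl)cyclohex-2-en-1-one | CC1=CC[C@@H](CC1=O)C(C)=C | starting material
2 | lithium (5S)-2-methyl-5-(prop-1-en-2-yl)cyclohex-1-en-1-olate (not isolated) | [Li]OC1=C(C)CC[C@@H](C1)C(C)=C | intermediate
3 | (2S,5S)-2-methyl-5-(prop-1-en-2-yl)cyclohexan-1-one (trans-dihydrocarvone) | C[C@H]1CC[C@@H](CC1=O)C(C)=C | intermediate
4 | (3S,6S)-6-methyl-3-(prop-1-en-2-yl)-2-(trifluoroacetyl)cyclohexan-1-one, C2 undefined, largely enolised (not isolated) | C[C@H]1CC[C@@H](C(C(=O)C(F)(F)F)C1=O)C(C)=C | intermediate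
5 | (3R,6S)-2-diazo-6-methyl-3-(prop-1-en-2-yl)cyclohexan-1-one | C[C@H]1CC[C@@H](C(=[N+]=[N-])C1=O)C(C)=C | intermediate
6 | [(2S,5R)-2-methyl-5-(prop-1-en-2-yl)cyclopentylidene]methanone, the ketene (not isolated) | O=C=C1[C@@H](C)CC[C@@H]1C(C)=C | intermediate
7 | methyl (1R,2S,5S)-2-methyl-5-(prop-1-en-2-yl)cyclopentane-1-carboxylate | COC(=O)[C@@H]1[C@@H](C)CC[C@@H]1C(C)=C | intermediate
8 | 2-[(1R,2R,3S)-2-(hydroxymethyl)-3-methylcyclopentyl]propan-1-ol, epimers at C2 of the propanol | OC[C@@H]1[C@@H](C)CC[C@@H]1C(C)CO | intermediate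
9 | (1R,2S,5R)-2-methyl-5-(1-oxopropan-2-yl)cyclopentane-1-carbaldehyde, iridodial (not isolated) | O=C[C@@H]1[C@@H](C)CC[C@@H]1C(C)C=O | intermediate
10 | (4aS,7S,7aR)-4,7-dimethyl-1,4a,5,6,7,7a-hexahydrocyclopenta[c]pyran-1-ol, anomer mixture | OC1OC=C(C)[C@H]2CC[C@H](C)[C@H]21 | intermediate
11 | triisopropyl{[(4aS,7S,7aR)-4,7-dimethyl-1,4a,5,6,7,7a-hexahydrocyclopenta[c]pyran-1-yl]oxy}silane, anomer mixture | CC(C)[Si](OC1OC=C(C)[C@H]2CC[C@H](C)[C@H]21)(C(C)C)C(C)C | intermediate
12 | 3-methylbutanoyl chloride | CC(C)CC(Cl)=O | starting material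
13 | N-methoxy-N,3-dimethylbutanamide | CC(C)CC(=O)N(C)OC | intermediate
14 | [(4aS,7S,7aR)-4,7-dimethyl-1-(triisopropylsilyloxy)-1,4a,5,6,7,7a-hexahydrocyclopenta[c]pyran-3-yl]lithium (not isolated) | CC(C)[Si](OC1OC([Li])=C(C)[C@H]2CC[C@H](C)[C@H]21)(C(C)C)C(C)C | intermediate
15 | 1-[(4aS,7S,7aR)-4,7-dimethyl-1-(triisopropylsilyloxy)-1,4a,5,6,7,7a-hexahydrocyclopenta[c]pyran-3-yl]-3-methylbutan-1-one, anomer mixture | CC(C)[Si](OC1OC(C(=O)CC(C)C)=C(C)[C@H]2CC[C@H](C)[C@H]21)(C(C)C)C(C)C | intermediate
16 | 1-(2-hydroxy-6-methylphenyl)ethan-1-one | CC(=O)c1c(C)cccc1O | starting material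
17 | 4-hydroxy-5-methyl-2H-chromen-2-one | Cc1cccc2oc(=O)cc(O)c12 | intermediate
18 | 4-hydroxy-5-methyl-3-[(1R,4aS,7S,7aR)-4,7-dimethyl-3-(3-methylbutanoyl)-1,4a,5,6,7,7a-hexahydrocyclopenta[c]pyran-1-yl]-2H-chromen-2-one | Cc1cccc2oc(=O)c(c(O)c12)[C@@H]1OC(C(=O)CC(C)C)=C(C)[C@H]2CC[C@H](C)[C@H]21 | intermediate
19 | 4-hydroxy-2-methoxy-5-methyl-3-[(1R,4aS,7S,7aR)-4,7-dimethyl-3-(3-methylbutanoyl)-1,4a,5,6,7,7a-hexahydrocyclopenta[c]pyran-1-yl]chromenylium trifluoromethanesulfonate (not isolated) | COc1[o+]c2cccc(C)c2c(O)c1[C@@H]1OC(C(=O)CC(C)C)=C(C)[C@H]2CC[C@H](C)[C@H]21.[O-]S(=O)(=O)C(F)(F)F | intermediate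
20 | 2-methoxy-5-methyl-3-[(1R,4aS,7S,7aR)-4,7-dimethyl-3-(3-methylbutanoyl)-1,4a,5,6,7,7a-hexahydrocyclopenta[c]pyran-1-yl]-4H-chromen-4-one | COc1oc2cccc(C)c2c(=O)c1[C@@H]1OC(C(=O)CC(C)C)=C(C)[C@H]2CC[C@H](C)[C@H]21 | target

Total step count: 11. Longest linear sequence: 9 steps (steps 1–6, 8, 10, 11, from (S)-carvone).

Steps most likely to fail

Step 3. The risk is poor facial selectivity in the enol protonation that sets C7a, because the flanking methyl and isopropenyl groups are of similar size. The fallback replaces kinetic control by thermodynamic control through the enol lactone. It sets out from 5: the photolysis product, now containing the C7a-epimeric ester methyl (1S,2S,5S)-2-methyl-5-(prop-1-en-2-yl)cyclopentane-1-carboxylate F1 beside 7, is carried through the conditions of step 4 to the epimeric diol 2-[(1R,2S,3S)-2-(hydroxymethyl)-3-methylcyclopentyl]propan-1-ol F2. Swern oxidation as in step 5 gives the epimeric dialdehyde (1S,2S,5R)-2-methyl-5-(1-oxopropan-2-yl)cyclopentane-1-carbaldehyde F3, which closes to the trans-fused lactol (4aS,7S,7aS)-4,7-dimethyl-1,4a,5,6,7,7a-hexahydrocyclopenta[c]pyran-1-ol F4 beside 10. The lactol mixture is oxidised with TEMPO (cat.) and PhI(OAc)2 in CH2Cl2 to the enol lactones, trans,cis-nepetalactone (4aS,7S,7aS)-4,7-dimethyl-5,6,7,7a-tetrahydrocyclopenta[c]pyran-1(4aH)-one F5 and its C7a epimer. DBU in hot toluene should then epimerise C7a of F5 towards the cis-fused lactone, cis,trans-nepetalactone (4aS,7S,7aR)-4,7-dimethyl-5,6,7,7a-tetrahydrocyclopenta[c]pyran-1(4aH)-one F6. Reduction with i-Bu2AlH in CH2Cl2 at −78 °C returns to the route at 10.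

Step 11. The risk is loss of regiocontrol (methylation at the 4-oxygen) or acid-promoted ionisation at C1 during alkylation. The fallback methylates before the carbon–carbon union. It sets out from 17 and 15: the simple coumarin 17 is treated with MeOTf in CH2Cl2 and then NaHCO3 (aq), where any 4-methoxy isomer is easily removed, to give 2-methoxy-5-methyl-4H-chromen-4-one F8. Its nucleophilic C3 (push–pull enol ether) is then joined to silyl acetal 15 with Me3SiOTf (cat.) in CH2Cl2 at −40 °C, which returns to the route directly at 20.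

Step 10. The risk is competing O-alkylation of the coumarin, double addition of the coumarin or Lewis-acid-induced decomposition of the acyl enol ether. The fallback uses a neutral condensation instead of an oxocarbenium ion. It sets out from 15: desilylation with Bu4NF/AcOH in THF gives the lactol 1-[(4aS,7S,7aR)-1-hydroxy-4,7-dimethyl-1,4a,5,6,7,7a-hexahydrocyclopenta[c]pyran-3-yl]-3-methylbutan-1-one F7, in equilibrium with its open keto-aldehyde. Condensation with 17 under ethylenediammonium diacetate in MeOH at rt should proceed by Knoevenagel condensation at C1 to the 3-alkylidenechromane-2,4-dione and oxa-Michael closure by the enol oxygen of the 1,2-diketone, returning to the route at 18.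

Further compounds
F1 | step 3 | methyl (1S,2S,5S)-2-methyl-5-(prop-1-en-2-yl)cyclopentane-1-carboxylate | COC(=O)[C@H]1[C@@H](C)CC[C@@H]1C(C)=C
F2 | step 3 | 2-[(1R,2S,3S)-2-(hydroxymethyl)-3-methylcyclopentyl]propan-1-ol | OC[C@H]1[C@@H](C)CC[C@@H]1C(C)CO
F3 | step 3 | (1S,2S,5R)-2-methyl-5-(1-oxopropan-2-yl)cyclopentane-1-carbaldehyde | O=C[C@H]1[C@@H](C)CC[C@@H]1C(C)C=O
F4 | step 3 | (4aS,7S,7aS)-4,7-dimethyl-1,4a,5,6,7,7a-hexahydrocyclopenta[c]pyran-1-ol | OC1OC=C(C)[C@H]2CC[C@H](C)[C@@H]21
F5 | step 3 | (4aS,7S,7aS)-4,7-dimethyl-5,6,7,7a-tetrahydrocyclopenta[c]pyran-1(4aH)-one | O=C1OC=C(C)[C@H]2CC[C@H](C)[C@@H]21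
F6 | step 3 | (4aS,7S,7aR)-4,7-dimethyl-5,6,7,7a-tetrahydrocyclopenta[c]pyran-1(4aH)-one | O=C1OC=C(C)[C@H]2CC[C@H](C)[C@H]21
F7 | step 10 | 1-[(4aS,7S,7aR)-1-hydroxy-4,7-dimethyl-1,4a,5,6,7,7a-hexahydrocyclopenta[c]pyran-3-yl]-3-methylbutan-1-one | OC1OC(C(=O)CC(C)C)=C(C)[C@H]2CC[C@H](C)[C@H]21
F8 | step 11 | 2-methoxy-5-methyl-4H-chromen-4-one | COc1cc(=O)c2c(C)cccc2o1
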